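Readings and results stem from a simulated flask from invented constants, noise included.

3 numbers are asked of this flask, two excesses and a conversion, and together they ask how long the lead of the left-handed product over the right-handed product lasts while the single-handed free catalyst works through the racemate.

| flask | left-handed substrate | right-handed substrate | partner | protic impurity | free catalyst | remark | time |
|---|---|---|---|---|---|---|---|
| alpha | 0.050 M | 0.050 M | 0.12 M | 5 mM | 0.50 mM | run made earlier |  |
| beta | 0.20 M | 0.20 M | 0.12 M | 5 mM | 0.50 mM | run made earlier |  |
| zeta | 0.10 M | 0.10 M | 0.12 M | 7.5 mM | 0.50 mM | run made earlier |  |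
| flask | 0.10 M | 0.10 M | 0.120 M | 5.00 mM | 0.50 mM |  | 25 min |

| run | time / min | left-handed product / % | right-handed product / % | left-handed substrate / % |
|---|---|---|---|---|
| alpha | 4.00 | 50 | 22 | 0 |
| alpha | 8.00 | 49 | 25 | 0 |
| alpha | 12.0 | 54 | 26 | 2 |
| alpha | 15.0 | 49 | 31 | 0 |
| alpha | 20.0 | 52 | 36 | 0 |
| alpha | 25.0 | 52 | 33 | 0 |
| beta | 1.50 | 23 | 0 | 23 |
| beta | 5.00 | 25 | 2 | 26 |
| beta | 8.00 | 28 | 1 | 25 |
| beta | 15.0 | 28 | 5 | 24 |
| beta | 20.0 | 28 | 4 | 21 |
| beta | 25.0 | 24 | 2 | 25 |
| zeta | 2.00 | 42 | 7 | 6 |
| zeta | 4.00 | 44 | 8 | 4 |
| zeta | 8.00 | 46 | 10 | 3 |
| zeta | 12.0 | 47 | 11 | 3 |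
| zeta | 25.0 | 47 | 11 | 3 |

(scatter of a reading: 2 percentage points)

- free catalyst is single-handed; left-handed substrate and right-handed substrate are mirror images of each other, charged as a racemate, each of them at the stated concentration
- steps that have been proposed: free catalyst + left-handed substrate <-> catalyst intermediate A; free catalyst + right-handed substrate <-> catalyst intermediate B; partner + catalyst intermediate A -> free catalyst + left-handed product; partner + catalyst intermediate B -> free catalyst + right-handed product; 2 free catalyst <-> resting dimer; partner + protic impurity -> quenched reagent; partner <-> dormant form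
- an excess is the difference of the two amounts in percent of their sum
- an excess is below zero if the other one leads

- excess of left-handed product over right-handed product in the product at 30 s
- excess of left-handed product over right-handed product in the product at 25 min
- part of the left-handed substrate and right-handed substrate charged together that has reacted at 25 min

Anna and Ben, arguing over this flask, share a budget. The zeta run stalled with product read at 58.0 % of the substrates charged, and partner minus protic impurity comes to 56.2 %, a gap within the scatter of the two readings summed. So both treat partner as the limiting reagent and book 57.5 % as the conversion of this flask.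

They also share a reading. At 8.00 min the zeta run leaves 6.00 % of its left-handed substrate and 80.0 % of its right-handed substrate, and the ratio of the logarithms of these fractions is the selectivity factor s, how many times faster a left-handed molecule is taken than a right-handed one, here 12.6. The readings at 2.00 min and 25.0 min give 14.1 and 11.3, so it carries wide scatter.

Anna holds that a fixed s means a fixed product ratio, so the excess is (s−1)/(s+1), or 85.3 %, at 30 s and at 25 min alike. Ben compares rates at one moment: left-handed product forms over right-handed product as s times the left-handed over the right-handed substrate concentration, and that ratio drifts down as the left-handed substrate goes. He points to the zeta excess, which reads 71.4 % at first and 62.1 % at the end. If a fraction y of the right-handed substrate remains, y^s of the left-handed remains, and the budget requires the two fractions to sum to 85.0 %. That gives y = 79.5 % and 5.53 % for the left-handed substrate, and so a final excess of 64.3 %.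

The forecast, holding that “partner sets the endpoint”, expects a falling excess like Ben's, 82 % at 30 s and 64 % at 25 min, and a conversion of 58 %.

The flask gives excesses of 78.7 % at 30 s and 68.2 % at 25 min and a conversion of 57.1 %: the excess sinks, in the direction Ben reckoned.

    free catalyst + left-handed substrate ⇌ catalyst intermediate A (K = 14.0 M⁻¹, k = 5400 M⁻¹ s⁻¹)
    free catalyst + right-handed substrate ⇌ catalyst intermediate B (K = 3.00 M⁻¹, k = 600 M⁻¹ s⁻¹)
    partner + catalyst intermediate A → free catalyst + left-handed product (k = 560 M⁻¹ s⁻¹)
    partner + catalyst intermediate B → free catalyst + right-handed product (k = 160 M⁻¹ s⁻¹)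
    2 free catalyst ⇌ resting dimer (K = 1200 M⁻¹, k = 2200 M⁻¹ s⁻¹)
    partner + protic impurity → quenched reagent (k = 2.10 M⁻¹ s⁻¹)
    partner ⇌ dormant form (K = 4.90, k = 0.0200 s⁻¹)

At 25.0 min the flask keeps, unbound, 4.0 % of its left-handed substrate against 82 % of its right-handed substrate, and the s read from the zeta run times the concentration ratio of these two is 0.622, which by Ben's rule has right-handed product forming faster at that moment. Anna's region is short partner: the neighbour charged with 0.072 M goes from 84.1 % to 82.7 %, and there the same ratio at the end is still 5.05.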